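The earlier runs and the new flask are simulated with made-up constants; scatter was added.

2.00% of the solid first end groups charged is the number to carry through this flask: it is the capping ceiling, the charge of one-sided end groups as a fraction of the charge of solid first end groups.

| setting | cedar | flask |
|---|---|---|
| solid first end groups | 0.050 M | 0.050 M |
| one-sided end groups | 1 mM | 1.00 mM |
| gas | 2.6 mM (held) | 2.6 mM (held) |
| remark | the very flask that is asked about, followed so far |  |
| time |  | 8.0 h |

- cedar (time / h: links / %, capped ends / %): 0.333: 0.7, 1.6; 0.667: 1.7, 2.0; 1.50: 4.9, 2.5; 4.00: 14.1, 1.5

(scatter of a reading: 0.3 percentage points)

- amounts and yields of links count idle adduct too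
- given per volume of solution although it is solid: solid first end groups
- at the start none of second end groups is dissolved
- steps under discussion: first end groups + second end groups -> links; first end groups + one-sided end groups -> capped ends; gas <-> second end groups; solid first end groups <-> first end groups; second end groups + links <-> idle adduct
- at the start none of the solid first end groups is in solution
- first end groups means what is dissolved; the solid is not counted in it

- amount of links in the flask at 8.0 h, in percent of the solid first end groups charged
- amount of capped ends in the flask at 8.0 h, in percent of the solid first end groups charged
- amount of idle adduct in the flask at 8.0 h, in percent of the solid first end groups charged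
- amount of first end groups in the flask at 8.0 h, in percent of the solid first end groups charged
- concentration of second end groups at 8.0 h, in M

Two ways lead to the capped ends at 8.0 h. The first is the balance of the one-sided end groups, charged in far smaller amount than the solid and so the limiting reagent of capping. Each capped end uses up one of them, so capped ends stop at 2.00%. The second is the cedar run, this same flask followed so far, whose last two readings of capped ends, 2.5% and 1.5%, average 2.00%.

The two numbers come from different things, a charge and a measurement, and they agree. They part in shape, though. Read alone, the cedar run climbs and then falls, as if capped ends were being consumed, and its reading at 1.50 h stands 0.5 percentage points above the ceiling. The balance has no room for that excess, so the readings are what cheats here: the scatter is 0.3 points, and the next reading lies 0.5 points below the ceiling. On a repeat, a point above 2.00% is therefore to be taken as scatter, not as a peak. The reckoning here commits to 2.00% for capped ends at 8.0 h.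

The forecast gives links 28.9%, capped ends 2%, idle adduct 2%, first end groups 2% and second end groups 0.002 M. On the capped ends its ground reads: “So capping is finished”.

This flask gives links 29.8%, capped ends 2.00%, level with the ceiling, idle adduct 25.9% (counted in the links), first end groups 2.96% and second end groups 7.96 × 10⁻⁴ M, so the forecast stands 24 points low on the adduct.

    first end groups + second end groups → links (k = 27.0 M⁻¹ min⁻¹)
    first end groups + one-sided end groups → capped ends (k = 150 M⁻¹ min⁻¹)
    gas ⇌ second end groups, rate k3*(csat - [second end groups]) (kL = 0.0330 min⁻¹)
    solid first end groups ⇌ first end groups, rate k4*(cs4 - [first end groups]) while solid is left; crystals form when [first end groups] > cs4 (solubility = 1.80 mM, k = 0.100 min⁻¹)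
    second end groups + links ⇌ idle adduct, settled at all times (K = 8400 M⁻¹)

Capping ran while one-sided end groups were there: at 0.800 h capped ends stood at 2.00%, with 0.0489% of the one-sided charge left. Linking went on with solid first end groups still present, 80.5% of the charge at 4.00 h and 65.3% at 8.00 h. The neighbour flask charged with 0.12 M of solid has a ceiling of 0.833%, and its capped ends stand at 0.833%.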